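Ring C is disconnected across O1–C2 and C3–C4. Two features are exploited. The four-atom chain O1–C8a–C4a–C4 on the oxygen-rich ring A can be unmasked as an ortho-quinone methide, the 4π heterodiene. The C2–C3 bond, whose aryl and hydroxy groups lie anti, maps onto an (E)-styryl ester, the 2π partner. One chiral-acid-catalysed inverse-demand [4+2] cycloaddition closes the pyran, makes both bonds and sets C2 and C3. The methoxy group left at C4 holds the oxidation level of the later ketone. The precursors are 3-prenyl-4,6-dimethoxysalicylaldehyde, activated in the flask by trimethyl orthoformate, and the (E)-enol acetate of O-acetylated (3-hydroxy-4-methoxyphenyl)acetaldehyde.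

Key step: step 6

Assumption: the sense of induction cannot be predicted for this new substrate pair. The two mirror images of the acid are equally available, and one calibration run settles which gives the (2R,3S) adduct.
Remark on descriptors: the geometry at C3 never changes after step 6. The label is S in chromans 13 and 14, where C2 outranks C4, and R in ketones 15–17, where C4 outranks C2.

Step 1
Reactants: 1 2-hydroxy-4,6-dimethoxybenzaldehyde; 2 3-chloro-3-methylbut-1-yne
Product: 3 2,4-dimethoxy-6-[(2-methylbut-3-yn-2-yl)oxy]benzaldehyde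
Conditions: K2CO3, KI (cat.), CuI (cat.), DMF, 60 °C
Reagents that add atoms: none
Why: Copper-assisted Williamson-type O-alkylation of a phenoxide with a tertiary propargylic chloride is the standard entry to aryl 1,1-dimethylpropargyl ethers, and K2CO3 in DMF is basic enough to free the phenol from its hydrogen bond to the formyl group.

Step 2
Reactants: 3 2,4-dimethoxy-6-[(2-methylbut-3-yn-2-yl)oxy]benzaldehyde
Product: 4 2,4-dimethoxy-6-[(2-methylbut-3-en-2-yl)oxy]benzaldehyde
Conditions: H2 (1 atm), Pd/CaCO3 poisoned with Pb(OAc)2, quinoline, EtOAc, rt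
Reagents that add atoms: none
Why: Lindlar semihydrogenation stops at the terminal alkene and spares the aldehyde and the aryl ether, and it must precede heating because the propargyl ether itself would rearrange to a 2,2-dimethylchromene.

Step 3
Reactants: 4 2,4-dimethoxy-6-[(2-methylbut-3-en-2-yl)oxy]benzaldehyde
Product: 5 2-hydroxy-4,6-dimethoxy-3-(3-methylbut-2-enyl)benzaldehyde
Conditions: o-xylene, 140 °C, base-washed glassware
Reagents that add atoms: none
Why: Aromatic Claisen rearrangement: the [3,3] shift can only reach the free ortho carbon (the other carries the formyl group), it inverts the allyl unit so that the 1,1-dimethylallyl ether becomes a normal prenyl group, and tautomerisation restores the hydrogen-bonded phenol.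

Step 4
Reactants: 6 isovanillin (3-hydroxy-4-methoxybenzaldehyde)
Product: 8 (3-hydroxy-4-methoxyphenyl)acetaldehyde, via methyl enol ether 7 (not isolated)
Conditions: Ph3P(CH2OMe)Cl, KOtBu (excess), THF, 0 °C → rt; then 2 M aq. HCl, 40 °C, same flask; used crude
Reagents that add atoms: (methoxymethyl)triphenylphosphonium chloride, COC[P+](c1ccccc1)(c1ccccc1)c1ccccc1.[Cl-]; water, O
Why: Wittig methoxymethylenation (extra base covers the phenol, whose meta phenoxide does not deactivate the aldehyde) followed by acid hydrolysis of the enol ether is the standard one-carbon homologation of a benzaldehyde to an arylacetaldehyde.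

Step 5
Reactants: 8 (3-hydroxy-4-methoxyphenyl)acetaldehyde
Product: 9 (E)-2-(3-acetoxy-4-methoxyphenyl)vinyl acetate
Conditions: Ac2O, KOAc, 120 °C; (E)-isomer isolated by chromatography and crystallisation
Reagents that add atoms: acetic anhydride, CC(=O)OC(C)=O
Why: Enol esterification: acetate removes a benzylic proton and the conjugated enolate, like the phenol, is O-acetylated; acyl transfer is reversible at this temperature, so the less crowded, fully conjugated (E)-isomer should be favoured, and the (Z)-isomer is removed (and can be resubmitted) because the alkene geometry is read out in step 6.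

Step 6
Reactants: 5 2-hydroxy-4,6-dimethoxy-3-(3-methylbut-2-enyl)benzaldehyde; 9 (E)-2-(3-acetoxy-4-methoxyphenyl)vinyl acetate; 10 trimethyl orthoformate
Product: 13 (2R,3S)-3-acetoxy-2-(3-acetoxy-4-methoxyphenyl)-4,5,7-trimethoxy-8-(3-methylbut-2-enyl)chroman (2,3-trans; either C4 epimer), via dimethyl acetal 11 (not isolated), via methoxy ortho-quinone methide 12 (not isolated)
Conditions: TRIP [3,3'-bis(2,4,6-triisopropylphenyl)-1,1'-binaphthyl-2,2'-diyl hydrogen phosphate] (10 mol %, the enantiomer that delivers (2R,3S)-13), 5 Å molecular sieves, PhMe, 0 °C → rt; 9 in excess, 5 added slowly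
Reagents that add atoms: none
Why: Proposed new method: the chiral acid first lets 5 exchange with 10 to acetal 11 and then expels methanol, giving the O-protonated form of 12, an oxocarbenium ion whose charge is spread over the three ring A oxygens and which stays hydrogen-bonded and ion-paired to the phosphate; the alkene of 9 attacks C4 with its acetoxy-bearing carbon (future C3) and O1 then collapses on the anisyl-stabilised C2 cation, a polar, highly asynchronous inverse-demand hetero-Diels–Alder reaction. The closest known reaction types are the achiral-acid three-component chroman synthesis from salicylaldehydes, orthoformates and styrenes and the chiral phosphoric or imidodiphosphoric acid [4+2] reactions of ortho-quinone methides with styrenes, enamides and tethered alkenes, but a 4-alkoxy quinone methide has not been combined with an enol ester under chiral-acid control. Ring C closes as the six-membered pyran of the [4+2] process, which in the stepwise limit is a 6-exo-trig attack of O1 on the para-quinone-methide-like cation. C3 is set in the C3–C4 bond formation by catalyst control (the phosphate pocket decides which alkene face meets bound 12), and C2 is set relative to C3 by the substrate, since suprafacial addition to the (E)-alkene and diequatorial closure of an open cation both give 2,3-trans, while the C4 epimer ratio is irrelevant because C4 becomes the ketone. The step needs regioselectivity, secured by pairing a strongly donating 4-methoxyphenyl group with an only weakly donating acyloxy oxygen (an enol ether would reverse the polarity), and chemoselectivity over the prenyl alkene, helped by excess 9 and slow addition of 5. The weak acid, low temperature and non-polar solvent are chosen so that the ortho-prenylphenol is not cyclised to a dimethylchroman and the enol ester is not methanolysed.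

Step 7
Reactants: 13 (2R,3S)-3-acetoxy-2-(3-acetoxy-4-methoxyphenyl)-4,5,7-trimethoxy-8-(3-methylbut-2-enyl)chroman
Product: 14 (2R,3S)-3-acetoxy-2-(3-acetoxy-4-methoxyphenyl)-4-hydroxy-5,7-dimethoxy-8-(3-methylbut-2-enyl)chroman (either C4 epimer)
Conditions: 0.05 M HCl, THF–H2O (3:1), 0.01 M in 13, rt
Reagents that add atoms: water, O
Why: SN1 solvolysis of an activated benzylic ether: loss of methanol gives a C4 cation stabilised by O1 and the 5- and 7-methoxy groups, the large excess of water captures it while high dilution suppresses attack by C6 of a second molecule, and C2 and C3 are not involved.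

Step 8
Reactants: 14 (2R,3S)-3-acetoxy-2-(3-acetoxy-4-methoxyphenyl)-4-hydroxy-5,7-dimethoxy-8-(3-methylbut-2-enyl)chroman
Product: 15 (2R,3R)-3-acetoxy-2-(3-acetoxy-4-methoxyphenyl)-5,7-dimethoxy-8-(3-methylbut-2-enyl)chroman-4-one
Conditions: Dess–Martin periodinane, pyridine, CH2Cl2, 0 °C → rt
Reagents that add atoms: none
Why: Dess–Martin oxidation of the secondary benzylic alcohol under buffered, non-enolising conditions gives the aryl ketone without touching the prenyl alkene or the esters, and both C4 epimers converge on one compound.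

Step 9
Reactants: 15 (2R,3R)-3-acetoxy-2-(3-acetoxy-4-methoxyphenyl)-5,7-dimethoxy-8-(3-methylbut-2-enyl)chroman-4-one
Product: 16 (2R,3R)-3-acetoxy-2-(3-acetoxy-4-methoxyphenyl)-5-hydroxy-7-methoxy-8-(3-methylbut-2-enyl)chroman-4-one
Conditions: MgI2 (anhydrous, 3 equiv), THF, 60 °C; then H2O
Reagents that add atoms: none
Why: Chelation-directed aryl methyl ether cleavage: magnesium bridges the C4 carbonyl and the peri O5, iodide removes only that methyl group by SN2, the reagent is established for 5-methoxy-8-prenylflavanones without damage to the prenyl group, and keeping both acetates on removes the competing chelation sites (3-OH/C4=O and 3'-OH/4'-OMe), any partial acetate loss being harmless.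

Step 10
Reactants: 16 (2R,3R)-3-acetoxy-2-(3-acetoxy-4-methoxyphenyl)-5-hydroxy-7-methoxy-8-(3-methylbut-2-enyl)chroman-4-one
Product: 17 (2R,3R)-3,5-dihydroxy-2-(3-hydroxy-4-methoxyphenyl)-7-methoxy-8-(3-methylbut-2-enyl)chroman-4-one (CNP0302743.1)
Conditions: HCl (0.5 M) in MeOH, 40 °C
Reagents that add atoms: none
Why: Acid-catalysed transesterification removes the aryl and the activated α-keto acetate together and avoids the enolate and ring-opened chalcone pathway by which base racemises dihydroflavonols, while the prenyl group, flanked by O1 and the 7-methoxy group, has no free phenol with which to cyclise.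

Compound list
1 | 2-hydroxy-4,6-dimethoxybenzaldehyde | COc1cc(O)c(C=O)c(OC)c1 | starting material
2 | 3-chloro-3-methylbut-1-yne | CC(C)(Cl)C#C | starting material
3 | 2,4-dimethoxy-6-[(2-methylbut-3-yn-2-yl)oxy]benzaldehyde | COc1cc(OC(C)(C)C#C)c(C=O)c(OC)c1 | intermediate
4 | 2,4-dimethoxy-6-[(2-methylbut-3-en-2-yl)oxy]benzaldehyde | COc1cc(OC(C)(C)C=C)c(C=O)c(OC)c1 | intermediate
5 | 2-hydroxy-4,6-dimethoxy-3-(3-methylbut-2-enyl)benzaldehyde | O=Cc1c(O)c(CC=C(C)C)c(OC)cc1OC | intermediate
6 | isovanillin | COc1ccc(C=O)cc1O | starting material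
7 | 2-methoxy-5-(2-methoxyvinyl)phenol (E/Z mixture, not isolated) | COC=Cc1ccc(OC)c(O)c1 | intermediate
8 | (3-hydroxy-4-methoxyphenyl)acetaldehyde | COc1ccc(CC=O)cc1O | intermediate
9 | (E)-2-(3-acetoxy-4-methoxyphenyl)vinyl acetate | CC(=O)O/C=C/c1ccc(OC)c(OC(C)=O)c1 | intermediate
10 | trimethyl orthoformate | COC(OC)OC | starting material
11 | 2-(dimethoxymethyl)-3,5-dimethoxy-6-(3-methylbut-2-enyl)phenol (not isolated) | COC(OC)c1c(O)c(CC=C(C)C)c(OC)cc1OC | intermediate
12 | 6-(methoxymethylidene)-3,5-dimethoxy-2-(3-methylbut-2-enyl)cyclohexa-2,4-dien-1-one, present as its O-protonated ion pair with the chiral phosphate (not isolated; exocyclic geometry undefined) | COC=C1C(=O)C(CC=C(C)C)=C(OC)C=C1OC | intermediate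
13 | (2R,3S)-3-acetoxy-2-(3-acetoxy-4-methoxyphenyl)-4,5,7-trimethoxy-8-(3-methylbut-2-enyl)chroman, 2,3-trans, either C4 epimer | COc1ccc([C@H]2Oc3c(CC=C(C)C)c(OC)cc(OC)c3C(OC)[C@@H]2OC(C)=O)cc1OC(C)=O | intermediate
14 | (2R,3S)-3-acetoxy-2-(3-acetoxy-4-methoxyphenyl)-4-hydroxy-5,7-dimethoxy-8-(3-methylbut-2-enyl)chroman, either C4 epimer | COc1ccc([C@H]2Oc3c(CC=C(C)C)c(OC)cc(OC)c3C(O)[C@@H]2OC(C)=O)cc1OC(C)=O | intermediate
15 | (2R,3R)-3-acetoxy-2-(3-acetoxy-4-methoxyphenyl)-5,7-dimethoxy-8-(3-methylbut-2-enyl)chroman-4-one | COc1ccc([C@H]2Oc3c(CC=C(C)C)c(OC)cc(OC)c3C(=O)[C@@H]2OC(C)=O)cc1OC(C)=O | intermediate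
16 | (2R,3R)-3-acetoxy-2-(3-acetoxy-4-methoxyphenyl)-5-hydroxy-7-methoxy-8-(3-methylbut-2-enyl)chroman-4-one | COc1ccc([C@H]2Oc3c(CC=C(C)C)c(OC)cc(O)c3C(=O)[C@@H]2OC(C)=O)cc1OC(C)=O | intermediate
17 | (2R,3R)-3,5-dihydroxy-2-(3-hydroxy-4-methoxyphenyl)-7-methoxy-8-(3-methylbut-2-enyl)chroman-4-one | COc1ccc([C@H]2Oc3c(CC=C(C)C)c(OC)cc(O)c3C(=O)[C@@H]2O)cc1O | target

Total step count: 10. Longest linear sequence: 8 steps (steps 1–3 and 6–10).

Steps most likely to fail

**Step 6.**
- The alkene may bond through its aryl-bearing carbon, which reverses the regiochemistry.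
- Capture of the strongly stabilised cation may be so slow that self-condensation through C6 of ring A, or addition to a prenyl alkene, takes over.
- Facial discrimination may be weak, because 9 offers the phosphate no hydrogen-bond donor.
- The acid may close the prenylphenol to a chroman.

The fallback uses known chemistry only. It sets out from 5 and 6 and returns at 15 through an enantioselective chalcone epoxidation. Phenol 5 is protected (NaH, MOMCl, DMF) as 2-(methoxymethoxy)-4,6-dimethoxy-3-(3-methylbut-2-enyl)benzaldehyde F1. MeMgBr (THF, 0 °C) gives the racemic 1-arylethanol F2, and Dess–Martin oxidation gives the acetophenone F3. Isovanillin 6 is protected (MOMCl, iPr2NEt, CH2Cl2) as 4-methoxy-3-(methoxymethoxy)benzaldehyde F4. Claisen–Schmidt condensation of the two (KOH, EtOH, rt) gives the (E)-chalcone F5. Juliá–Colonna epoxidation (poly-L-leucine, urea–H2O2, DBU, THF) is nucleophilic and therefore ignores the prenyl alkene, and it gives the (αR,βS)-epoxyketone F6. HCl in MeOH (45 °C) removes both MOM groups, and the freed phenol opens the epoxide at the benzylic carbon with inversion, while the α-carbon keeps its configuration. The product is the (2R,3R)-5-O-methyl dihydroflavonol F7. Ac2O in pyridine then gives 15.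

**Step 7.**
- The C4 cation may be intercepted by C6 of a second molecule, giving oligomers.
- It may lose the C3 proton to give a chromene, which would erase C3.
- The 3-acetate may participate, with acyl migration to O4.

The fallback sets out from 13 and returns at 15. It does not ionise the C4–O bond. Instead the C4–H bond is removed as hydride with DDQ in CH2Cl2–pH 7 buffer (0 °C → rt), the known oxidative cleavage of electron-rich benzylic methyl ethers. Water adds to the tertiary oxocarbenium ion and the hemiketal collapses to the ketone. Step 8 is skipped as well and no new compound is made. Competing hydride abstraction from the benzylic–allylic CH2 at C8 would have to be watched.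

**Step 9.**
- Ether cleavage may be incomplete or unselective.
- Traces of acid may add to the prenyl alkene.
- The Lewis acid may open ring C towards the chalcone, with erosion of enantiopurity.

The fallback sets out from 1 and returns at 17. The O5 methyl group is exchanged for an acid-labile group before any sensitive function exists. AlCl3 (CH2Cl2, reflux) cleaves the methyl ether ortho to the formyl group and gives 2,6-dihydroxy-4-methoxybenzaldehyde F8. One equivalent of MOMCl with iPr2NEt gives 2-hydroxy-4-methoxy-6-(methoxymethoxy)benzaldehyde F9. The conditions of steps 1–3, with 2, then give the propargyl ether F10, the 1,1-dimethylallyl ether F11 and the prenyl salicylaldehyde F12. The conditions of steps 6–8, with 9 and 10, give the 5-O-MOM cycloadduct F13, the 5-O-MOM chroman-4-ol F14 and the 5-O-MOM chroman-4-one F15. The HCl in MeOH of step 10 removes the MOM group together with both acetates and gives 17, so no Lewis acid meets the finished skeleton.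

Further compounds
F1 | step 6 | 2-(methoxymethoxy)-4,6-dimethoxy-3-(3-methylbut-2-enyl)benzaldehyde | O=Cc1c(OCOC)c(CC=C(C)C)c(OC)cc1OC
F2 | step 6 | 1-[4,6-dimethoxy-2-(methoxymethoxy)-3-(3-methylbut-2-enyl)phenyl]ethanol (racemic) | CC(O)c1c(OCOC)c(CC=C(C)C)c(OC)cc1OC
F3 | step 6 | 1-[4,6-dimethoxy-2-(methoxymethoxy)-3-(3-methylbut-2-enyl)phenyl]ethanone | CC(=O)c1c(OCOC)c(CC=C(C)C)c(OC)cc1OC
F4 | step 6 | 4-methoxy-3-(methoxymethoxy)benzaldehyde | COCOc1cc(C=O)ccc1OC
F5 | step 6 | (E)-1-[4,6-dimethoxy-2-(methoxymethoxy)-3-(3-methylbut-2-enyl)phenyl]-3-[4-methoxy-3-(methoxymethoxy)phenyl]prop-2-en-1-one | COc1cc(OC)c(C(=O)/C=C/c2ccc(OC)c(OCOC)c2)c(OCOC)c1CC=C(C)C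
F6 | step 6 | [4,6-dimethoxy-2-(methoxymethoxy)-3-(3-methylbut-2-enyl)phenyl]{(2R,3S)-3-[4-methoxy-3-(methoxymethoxy)phenyl]oxiran-2-yl}methanone | COc1cc(OC)c(C(=O)[C@@H]2O[C@H]2c3ccc(OC)c(OCOC)c3)c(OCOC)c1CC=C(C)C
F7 | step 6 | (2R,3R)-3-hydroxy-2-(3-hydroxy-4-methoxyphenyl)-5,7-dimethoxy-8-(3-methylbut-2-enyl)chroman-4-one | COc1ccc([C@H]2Oc3c(CC=C(C)C)c(OC)cc(OC)c3C(=O)[C@@H]2O)cc1O
F0 | step 7 | none | none
F8 | step 9 | 2,6-dihydroxy-4-methoxybenzaldehyde | COc1cc(O)c(C=O)c(O)c1
F9 | step 9 | 2-hydroxy-4-methoxy-6-(methoxymethoxy)benzaldehyde | COCOc1cc(OC)cc(O)c1C=O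
F10 | step 9 | 4-methoxy-2-(methoxymethoxy)-6-[(2-methylbut-3-yn-2-yl)oxy]benzaldehyde | COCOc1cc(OC)cc(OC(C)(C)C#C)c1C=O
F11 | step 9 | 4-methoxy-2-(methoxymethoxy)-6-[(2-methylbut-3-en-2-yl)oxy]benzaldehyde | COCOc1cc(OC)cc(OC(C)(C)C=C)c1C=O
F12 | step 9 | 2-hydroxy-4-methoxy-6-(methoxymethoxy)-3-(3-methylbut-2-enyl)benzaldehyde | O=Cc1c(O)c(CC=C(C)C)c(OC)cc1OCOC
F13 | step 9 | (2R,3S)-3-acetoxy-2-(3-acetoxy-4-methoxyphenyl)-4,7-dimethoxy-5-(methoxymethoxy)-8-(3-methylbut-2-enyl)chroman, either C4 epimer | COc1ccc([C@H]2Oc3c(CC=C(C)C)c(OC)cc(OCOC)c3C(OC)[C@@H]2OC(C)=O)cc1OC(C)=O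
F14 | step 9 | (2R,3S)-3-acetoxy-2-(3-acetoxy-4-methoxyphenyl)-4-hydroxy-7-methoxy-5-(methoxymethoxy)-8-(3-methylbut-2-enyl)chroman, either C4 epimer | COc1ccc([C@H]2Oc3c(CC=C(C)C)c(OC)cc(OCOC)c3C(O)[C@@H]2OC(C)=O)cc1OC(C)=O
F15 | step 9 | (2R,3R)-3-acetoxy-2-(3-acetoxy-4-methoxyphenyl)-7-methoxy-5-(methoxymethoxy)-8-(3-methylbut-2-enyl)chroman-4-one | COc1ccc([C@H]2Oc3c(CC=C(C)C)c(OC)cc(OCOC)c3C(=O)[C@@H]2OC(C)=O)cc1OC(C)=O
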